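The bond between arene carbon C6 and the quaternary oxirane carbon C8 is the disconnection on which the route rests. Numbering: arene C1 (ester oxygen), C3 (methyl), C4 (methoxy), C6 (side chain); side chain C8 (quaternary oxirane carbon), C9 (oxirane CH2), C10 (CH2O). C6 is ortho to the C1 oxygen, whereas the para carbon C4 is blocked by methoxy and the second ortho carbon C2 is crowded by the C3 methyl, so a titanium-bound phenol can hand only C6 to a chelated ketone. One ortho Friedel–Crafts hydroxyalkylation joins commercial 4-methoxy-3-methylphenol to ethyl bromopyruvate, sets the C8 carbinol configuration and brings in C9 as CH2Br and C10 as the ester. Four functional-group steps then finish the target.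

Key step: step 1

Assumption: (S)-BINOL is taken to expose the Re face of the titanium-chelated ketone of 2, which gives the (2S)-carbinol needed; should the sense of induction be the opposite, (R)-BINOL is used and nothing else changes.

Step 1
Reactants: 1 4-methoxy-3-methylphenol; 2 ethyl bromopyruvate
Product: 3 ethyl (2S)-3-bromo-2-hydroxy-2-(2-hydroxy-5-methoxy-4-methylphenyl)propanoate
Conditions: Ti(OiPr)4 (10 mol%), (S)-BINOL (20 mol%), 4 Å MS, toluene, rt, iPrOH stripped; then 1, 2 (1.2 equiv, freshly distilled, slow addition), toluene, −20 → 0 °C; aq. potassium sodium tartrate work-up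
Reagents that add atoms: none
Why: Phenol 1 should exchange onto the BINOL-bound tetravalent titanium centre while keto ester 2 chelates the same metal through its ketone and ester carbonyl oxygens; C6 then attacks the ketone carbon through a six-membered cyclic transition state and proton loss restores the arene. The closest known reaction type is the titanium–BINOL-catalysed ortho Friedel–Crafts hydroxyalkylation of phenols with glyoxylates and pyruvates, of which the more electrophilic alpha-bromo keto ester is a new member. No ring is closed; the step forms only the C6–C8 bond and the C8 carbinol. The C8 configuration is set by the ligand, the (S)-BINOL pocket being expected to leave the Re face of the chelated ketone open, which gives the (2S)-carbinol. Regioselectivity for C6 over C2 and C5 follows from delivery by the phenol-bound metal (ortho only) and from the C3 methyl crowding C2, with C4 blocked by methoxy. Carbonyl addition should prevail over O-alkylation or bromide displacement because no free phenoxide is present, and the isopropanol-free catalyst and low temperature should suppress ester exchange and lactonisation.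

Step 2
Reactants: 3 ethyl (2S)-3-bromo-2-hydroxy-2-(2-hydroxy-5-methoxy-4-methylphenyl)propanoate; 4 angelic acid
Product: 6 ethyl (2S)-3-bromo-2-hydroxy-2-{5-methoxy-4-methyl-2-[(2Z)-2-methylbut-2-enoyloxy]phenyl}propanoate, via angelic 2,4,6-trichlorobenzoic anhydride 5 (not isolated)
Conditions: 4, 2,4,6-Cl3C6H2COCl, Et3N, toluene, rt; then 3, Et3N, toluene, −20 → 0 °C (no DMAP)
Reagents that add atoms: none
Why: In this Yamaguchi-type mixed-anhydride esterification only the phenol is nucleophilic (the tertiary alpha-hydroxy ester hydroxyl is inert), while leaving out nucleophilic catalysts at low temperature should keep the Z geometry and the amine is too weak to form a phenoxide that could displace the C9 bromide.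

Step 3
Reactants: 6 ethyl (2S)-3-bromo-2-hydroxy-2-{5-methoxy-4-methyl-2-[(2Z)-2-methylbut-2-enoyloxy]phenyl}propanoate
Product: 7 2-[(2S)-1-bromo-2,3-dihydroxypropan-2-yl]-4-methoxy-5-methylphenyl (2Z)-2-methylbut-2-enoate
Conditions: BH3·SMe2 (1.1 equiv), NaBH4 (5 mol%), THF, 0 °C → rt; MeOH quench, co-evaporation
Reagents that add atoms: none
Why: In this hydroxyl-directed borane reduction of an alpha-hydroxy ester the C8 hydroxyl binds boron and, after activation by catalytic borohydride, delivers hydride intramolecularly to the adjacent ethyl ester only, under non-basic conditions that should spare the aryl angelate, the C–Br bond and the C8 configuration.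

Step 4
Reactants: 7 2-[(2S)-1-bromo-2,3-dihydroxypropan-2-yl]-4-methoxy-5-methylphenyl (2Z)-2-methylbut-2-enoate; 8 tigloyl chloride
Product: 9 (2S)-3-bromo-2-hydroxy-2-{5-methoxy-4-methyl-2-[(2Z)-2-methylbut-2-enoyloxy]phenyl}propyl (2E)-2-methylbut-2-enoate
Conditions: pyridine, CH2Cl2, −20 → 0 °C
Reagents that add atoms: none
Why: In this pyridine-mediated acylation with an acid chloride the primary C10 hydroxyl should react while the fully substituted benzylic C8 hydroxyl stays free, and the tigloyl group has the stable E geometry so no isomerisation is at stake.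

Step 5
Reactants: 9 (2S)-3-bromo-2-hydroxy-2-{5-methoxy-4-methyl-2-[(2Z)-2-methylbut-2-enoyloxy]phenyl}propyl (2E)-2-methylbut-2-enoate
Product: 10 [(2R)-2-{5-methoxy-4-methyl-2-[(2Z)-2-methylbut-2-enoyloxy]phenyl}oxiran-2-yl]methyl (2E)-2-methylbut-2-enoate
Conditions: DBU (1.3 equiv), MeCN, 0 °C; pH 7 buffer work-up, Et3N-washed silica
Reagents that add atoms: none
Why: In this intramolecular Williamson etherification (3-exo-tet bromohydrin closure) the C8 oxygen displaces bromide at C9 without breaking any bond to C8, so the configuration is kept (the descriptor changes from S to R only through the priority rules), a non-nucleophilic amidine in an aprotic solvent spares both esters, and closing after tigloylation excludes Payne-type scrambling of a free epoxy alcohol.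

Compound list
1 | 4-methoxy-3-methylphenol | Cc1cc(O)ccc1OC | starting material
2 | ethyl bromopyruvate | CCOC(=O)C(=O)CBr | starting material
3 | ethyl (2S)-3-bromo-2-hydroxy-2-(2-hydroxy-5-methoxy-4-methylphenyl)propanoate | Oc1cc(C)c(OC)cc1[C@](O)(C(=O)OCC)CBr | intermediate
4 | angelic acid, (2Z)-2-methylbut-2-enoic acid | C/C=C(/C)C(=O)O | starting material
5 | angelic 2,4,6-trichlorobenzoic anhydride | C/C=C(/C)C(=O)OC(=O)c1c(Cl)cc(Cl)cc1Cl | intermediate
6 | ethyl (2S)-3-bromo-2-hydroxy-2-{5-methoxy-4-methyl-2-[(2Z)-2-methylbut-2-enoyloxy]phenyl}propanoate | C/C=C(/C)C(=O)Oc1cc(C)c(OC)cc1[C@](O)(C(=O)OCC)CBr | intermediate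
7 | 2-[(2S)-1-bromo-2,3-dihydroxypropan-2-yl]-4-methoxy-5-methylphenyl (2Z)-2-methylbut-2-enoate | C/C=C(/C)C(=O)Oc1cc(C)c(OC)cc1[C@](O)(CO)CBr | intermediate
8 | tigloyl chloride, (2E)-2-methylbut-2-enoyl chloride | C/C=C(\C)C(=O)Cl | starting material
9 | (2S)-3-bromo-2-hydroxy-2-{5-methoxy-4-methyl-2-[(2Z)-2-methylbut-2-enoyloxy]phenyl}propyl (2E)-2-methylbut-2-enoate | C/C=C(/C)C(=O)Oc1cc(C)c(OC)cc1[C@](O)(COC(=O)/C(C)=C/C)CBr | intermediate
10 | [(2R)-2-{5-methoxy-4-methyl-2-[(2Z)-2-methylbut-2-enoyloxy]phenyl}oxiran-2-yl]methyl (2E)-2-methylbut-2-enoate | C/C=C(/C)C(=O)Oc1cc(C)c(OC)cc1[C@]1(COC(=O)/C(C)=C/C)CO1 | target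

Total step count: 5. Longest linear sequence: 5 steps (1 and 2 to 10).

Steps most likely to fail

Step 1. The adduct is a strong chelator for titanium, so turnover may stall. The ligand-free background addition to the very electrophilic bromo ketone may also erode facial selectivity. Fallback (sets out from 1, comes back at 3): 1 is deprotonated with EtMgBr in Et2O/toluene to bromomagnesium 4-methoxy-3-methylphenolate F1. This stoichiometric phenolate adds ortho-specifically through a magnesium chelate to 2 in toluene at 0 °C and should give, after dilute HCl work-up, racemic ethyl 3-bromo-2-hydroxy-2-(2-hydroxy-5-methoxy-4-methylphenyl)propanoate F2. Preparative chromatography on a chiral stationary phase then delivers the (2S)-enantiomer 3.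

Step 3. Free borane may hydroborate the angelate double bond, or hydride may reach the aryl ester, before the hindered C8 hydroxyl has captured the boron. Fallback (sets out from 3, comes back at 7): the order of reduction and acylation is swapped. 3, which has no unsaturated ester, is reduced with BH3·SMe2 (3 equiv) and NaBH4 (10 mol%) in THF, followed by MeOH, to (2S)-3-bromo-2-(2-hydroxy-5-methoxy-4-methylphenyl)propane-1,2-diol F3. The phenol of F3 is then acylated selectively with mixed anhydride 5 (from 4 as in step 2) and Et3N in toluene at −20 °C without DMAP; under these conditions aliphatic hydroxyls should not react. This gives 7.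

Step 5. The angeloyl group may transfer from the aryl oxygen to the neighbouring C8 alkoxide faster than the ring closes, after which the freed phenoxide would alkylate C9. Fallback (sets out from 3, comes back at 10): the aryl ester is brought in only after the oxirane exists.
- 3 is silylated at the phenol with TIPSOTf and 2,6-lutidine in CH2Cl2 at −78 °C to ethyl (2S)-3-bromo-2-hydroxy-2-{5-methoxy-4-methyl-2-[tri(propan-2-yl)silyloxy]phenyl}propanoate F4.
- BH3·SMe2 with catalytic NaBH4 reduces F4 to (2S)-3-bromo-2-{5-methoxy-4-methyl-2-[tri(propan-2-yl)silyloxy]phenyl}propane-1,2-diol F5.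
- 8 and pyridine give (2S)-3-bromo-2-hydroxy-2-{5-methoxy-4-methyl-2-[tri(propan-2-yl)silyloxy]phenyl}propyl (2E)-2-methylbut-2-enoate F6.
- DBU in MeCN closes F6 to [(2R)-2-{5-methoxy-4-methyl-2-[tri(propan-2-yl)silyloxy]phenyl}oxiran-2-yl]methyl (2E)-2-methylbut-2-enoate F7; the bulky silyl group should not migrate.
- CsF in MeCN at 0 °C in the presence of excess 5 cleaves the aryl silyl ether and acylates the phenoxide as it forms (desilylative acylation) to give 10.

Further compounds
F1 | step 1 | bromomagnesium 4-methoxy-3-methylphenolate | Cc1cc(O[Mg]Br)ccc1OC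
F2 | step 1 | racemic ethyl 3-bromo-2-hydroxy-2-(2-hydroxy-5-methoxy-4-methylphenyl)propanoate | CCOC(=O)C(O)(CBr)c1cc(OC)c(C)cc1O
F3 | step 3 | (2S)-3-bromo-2-(2-hydroxy-5-methoxy-4-methylphenyl)propane-1,2-diol | Oc1cc(C)c(OC)cc1[C@](O)(CO)CBr
F4 | step 5 | ethyl (2S)-3-bromo-2-hydroxy-2-{5-methoxy-4-methyl-2-[tri(propan-2-yl)silyloxy]phenyl}propanoate | CC(C)[Si](C(C)C)(C(C)C)Oc1cc(C)c(OC)cc1[C@](O)(C(=O)OCC)CBr
F5 | step 5 | (2S)-3-bromo-2-{5-methoxy-4-methyl-2-[tri(propan-2-yl)silyloxy]phenyl}propane-1,2-diol | CC(C)[Si](C(C)C)(C(C)C)Oc1cc(C)c(OC)cc1[C@](O)(CO)CBr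
F6 | step 5 | (2S)-3-bromo-2-hydroxy-2-{5-methoxy-4-methyl-2-[tri(propan-2-yl)silyloxy]phenyl}propyl (2E)-2-methylbut-2-enoate | CC(C)[Si](C(C)C)(C(C)C)Oc1cc(C)c(OC)cc1[C@](O)(COC(=O)/C(C)=C/C)CBr
F7 | step 5 | [(2R)-2-{5-methoxy-4-methyl-2-[tri(propan-2-yl)silyloxy]phenyl}oxiran-2-yl]methyl (2E)-2-methylbut-2-enoate | CC(C)[Si](C(C)C)(C(C)C)Oc1cc(C)c(OC)cc1[C@]1(COC(=O)/C(C)=C/C)CO1
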